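**Retrosynthetic overview**
1. Ring C is formed last. The O1–C2 bond of flavone 20 comes from acid cyclodehydration of the o-hydroxyaryl 1,3-diketone 18.
2. Key C–C bond (flavone C3–C2): crossed Claisen condensation of the enolate of ring A ketone 9 with ring B aroyl chloride 15.
3. Ketone 9 comes from 3,4-dimethoxyphenol 1 by MOM protection, directed ortho-lithiation/formylation, MeMgBr addition, oxidation and MOM removal.
4. Chloride 15 comes from 3,4,5-trimethoxyphenol 10 by O-methylation, lithiation/carboxylation and chlorination.
5. Rings A and B are bought as arenes, so ring C is the only ring built.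

Assumption: the target SMILES has no stereocentre and the C2–C1' aryl axis rotates freely at room temperature. The compound is therefore achiral and needs no enantiocontrol. The transient stereocentres in 4, 6, 7 and 19 are racemic and are erased later.

**Step 1**
Reactants: 1 3,4-dimethoxyphenol
Product: 2 1,2-dimethoxy-4-(methoxymethoxy)benzene
Conditions: MOMCl (1.3 equiv), i-Pr2NEt (1.6 equiv), CH2Cl2, 0 °C → rt, 12 h
Reagents that add atoms: chloromethyl methyl ether (MOMCl), COCCl
Why: Williamson-type O-alkylation (MOM protection) of the only acidic OH masks the phenol and installs a chelating ortho-directing group, and no stereocentre is formed.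

**Step 2**
Reactants: 2 1,2-dimethoxy-4-(methoxymethoxy)benzene
Product: 5 2,3-dimethoxy-6-(methoxymethoxy)benzaldehyde, via aryllithium 3 (not isolated), via lithium hemiaminal alkoxide 4 (not isolated)
Conditions: n-BuLi (1.2 equiv), TMEDA (1.2 equiv), THF, −20 → 0 °C, 2 h; DMF (2 equiv), −78 °C → rt; then H2O
Reagents that add atoms: N,N-dimethylformamide, CN(C)C=O
Why: In this directed ortho-metalation the ring CH flanked by OMOM and OMe is acidified and chelated by both groups, so it is lithiated selectively, and DMF formylates the aryllithium through adduct 4, which survives until the quench and so prevents over-addition.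

**Step 3**
Reactants: 5 2,3-dimethoxy-6-(methoxymethoxy)benzaldehyde
Product: 7 rac-1-[2,3-dimethoxy-6-(methoxymethoxy)phenyl]ethan-1-ol, via bromomagnesium alkoxide 6 (not isolated)
Conditions: MeMgBr (1.3 equiv), THF, 0 °C → rt, 1 h; then sat. aq NH4Cl
Reagents that add atoms: methylmagnesium bromide, C[Mg]Br
Why: Grignard 1,2-addition to a non-enolisable aldehyde is clean, and the new carbinol centre forms racemic, which does not matter because step 4 removes it.

**Step 4**
Reactants: 7 rac-1-[2,3-dimethoxy-6-(methoxymethoxy)phenyl]ethan-1-ol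
Product: 8 1-[2,3-dimethoxy-6-(methoxymethoxy)phenyl]ethan-1-one
Conditions: IBX (1.5 equiv), EtOAc, 75 °C, 4 h; filter
Reagents that add atoms: none
Why: IBX oxidation of a secondary benzylic alcohol runs under neutral conditions that leave the MOM acetal and the aryl methyl ethers untouched, and it erases the carbinol stereocentre.

**Step 5**
Reactants: 8 1-[2,3-dimethoxy-6-(methoxymethoxy)phenyl]ethan-1-one
Product: 9 1-(6-hydroxy-2,3-dimethoxyphenyl)ethan-1-one
Conditions: conc. HCl (cat.), MeOH, 50 °C, 2 h
Reagents that add atoms: none
Why: Acid-catalysed acetal exchange (MOM cleavage) frees the phenol under conditions far too mild to touch aryl methyl ethers or the ketone, and the product is stabilised by its OH···O=C hydrogen bond.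

**Step 6**
Reactants: 10 3,4,5-trimethoxyphenol
Product: 11 1,2,3,5-tetramethoxybenzene
Conditions: MeI (1.5 equiv), K2CO3 (2 equiv), acetone, reflux, 8 h
Reagents that add atoms: iodomethane, CI
Why: Williamson ether synthesis on an unhindered phenol is essentially quantitative and gives a symmetric arene whose two ring CH positions are equivalent.

**Step 7**
Reactants: 11 1,2,3,5-tetramethoxybenzene
Product: 14 2,3,4,6-tetramethoxybenzoic acid, via aryllithium 12 (not isolated), via lithium carboxylate 13 (not isolated)
Conditions: n-BuLi (1.1 equiv), THF, 0 °C → rt, 1.5 h; dry CO2 (excess), −78 → 0 °C; then cold 1 M HCl to pH 3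
Reagents that add atoms: carbon dioxide, O=C=O
Why: Directed ortho-metalation removes one of the two symmetry-equivalent protons, each flanked by two methoxy groups, and carboxylation of the aryllithium followed by a cold dilute acid quench gives the acid without protodecarboxylation.

**Step 8**
Reactants: 14 2,3,4,6-tetramethoxybenzoic acid
Product: 15 2,3,4,6-tetramethoxybenzoyl chloride
Conditions: (COCl)2 (1.5 equiv), DMF (cat.), CH2Cl2, 0 °C → rt, 2 h; evaporate, use crude the same day
Reagents that add atoms: oxalyl chloride, O=C(Cl)C(=O)Cl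
Why: DMF-catalysed acid chloride formation (Vilsmeier-type activation) works at or below room temperature, gives only gaseous by-products, and avoids the heat that would decarboxylate this electron-rich acid.

**Step 9 (key step)**
Reactants: 9 1-(6-hydroxy-2,3-dimethoxyphenyl)ethan-1-one; 15 2,3,4,6-tetramethoxybenzoyl chloride
Product: 18 1-(6-hydroxy-2,3-dimethoxyphenyl)-3-(2,3,4,6-tetramethoxyphenyl)propane-1,3-dione, via dilithium dianion 16 (not isolated), via dilithium diketonate 17 (not isolated)
Conditions: 9, LiN(SiMe3)2 (3.3 equiv), THF, −78 °C 1 h → −10 °C 2 h; recool to −78 °C, 15 (1.0 equiv) in THF, −78 °C 1 h → rt 4 h; then ice/dilute HCl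
Reagents that add atoms: none
Why: In this crossed Claisen condensation the enolate carbon of dianion 16 is much more nucleophilic than the chelated lithium phenoxide, the acyl partner cannot enolise, and the third equivalent of base converts the product to diketonate 17, which drives the reaction and blocks a second acylation.

**Step 10**
Reactants: 18 1-(6-hydroxy-2,3-dimethoxyphenyl)-3-(2,3,4,6-tetramethoxyphenyl)propane-1,3-dione
Product: 20 5,6,2',3',4',6'-hexamethoxyflavone, via cyclic hemiketal 19 (not isolated)
Conditions: H2SO4 (0.5 vol %, cat.), glacial AcOH, 95–100 °C, 1 h; pour into water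
Reagents that add atoms: none
Why: In this acid-catalysed cyclodehydration the phenol adds to the aroyl carbonyl to give hemiketal 19, which loses water irreversibly to the conjugated 4-pyranone of ring C, and the hemiketal stereocentre disappears so 20 is achiral.

**Compound list**
1 | 3,4-dimethoxyphenol | COc1ccc(O)cc1OC | starting material
2 | 1,2-dimethoxy-4-(methoxymethoxy)benzene | COCOc1ccc(OC)c(OC)c1 | intermediate
3 | [2,3-dimethoxy-6-(methoxymethoxy)phenyl]lithium (aryllithium) | COCOc1ccc(OC)c(OC)c1[Li] | intermediate
4 | lithium (dimethylamino)[2,3-dimethoxy-6-(methoxymethoxy)phenyl]methanolate (hemiaminal alkoxide, racemic) | COCOc1ccc(OC)c(OC)c1C(O[Li])N(C)C | intermediate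
5 | 2,3-dimethoxy-6-(methoxymethoxy)benzaldehyde | COCOc1ccc(OC)c(OC)c1C=O | intermediate
6 | bromomagnesium 1-[2,3-dimethoxy-6-(methoxymethoxy)phenyl]ethan-1-olate (racemic) | COCOc1ccc(OC)c(OC)c1C(C)O[Mg]Br | intermediate
7 | rac-1-[2,3-dimethoxy-6-(methoxymethoxy)phenyl]ethan-1-ol | COCOc1ccc(OC)c(OC)c1C(C)O | intermediate
8 | 1-[2,3-dimethoxy-6-(methoxymethoxy)phenyl]ethan-1-one | COCOc1ccc(OC)c(OC)c1C(C)=O | intermediate
9 | 1-(6-hydroxy-2,3-dimethoxyphenyl)ethan-1-one | CC(=O)c1c(O)ccc(OC)c1OC | intermediate
10 | 3,4,5-trimethoxyphenol | COc1cc(O)cc(OC)c1OC | starting material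
11 | 1,2,3,5-tetramethoxybenzene | COc1cc(OC)c(OC)c(OC)c1 | intermediate
12 | (2,3,4,6-tetramethoxyphenyl)lithium (aryllithium) | COc1cc(OC)c([Li])c(OC)c1OC | intermediate
13 | lithium 2,3,4,6-tetramethoxybenzoate | COc1cc(OC)c(C(=O)O[Li])c(OC)c1OC | intermediate
14 | 2,3,4,6-tetramethoxybenzoic acid | COc1cc(OC)c(C(=O)O)c(OC)c1OC | intermediate
15 | 2,3,4,6-tetramethoxybenzoyl chloride | COc1cc(OC)c(C(=O)Cl)c(OC)c1OC | intermediate
16 | dilithium dianion of 9 (lithium phenoxide plus lithium enolate) | C=C(O[Li])c1c(O[Li])ccc(OC)c1OC | intermediate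
17 | dilithium salt of 18 (lithium phenoxide plus chelated Z-enolate) | [Li]O/C(=C\C(=O)c1c(O[Li])ccc(OC)c1OC)c1c(OC)cc(OC)c(OC)c1OC | intermediate
18 | 1-(6-hydroxy-2,3-dimethoxyphenyl)-3-(2,3,4,6-tetramethoxyphenyl)propane-1,3-dione | COc1cc(OC)c(C(=O)CC(=O)c2c(O)ccc(OC)c2OC)c(OC)c1OC | intermediate
19 | rac-2-hydroxy-5,6-dimethoxy-2-(2,3,4,6-tetramethoxyphenyl)chroman-4-one (cyclic hemiketal) | COc1cc(OC)c(C2(O)CC(=O)c3c(OC)c(OC)ccc3O2)c(OC)c1OC | intermediate
20 | 5,6,2',3',4',6'-hexamethoxyflavone (achiral) | COc1cc(OC)c(-c2cc(=O)c3c(OC)c(OC)ccc3o2)c(OC)c1OC | target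

**Totals**
Total step count: 10. Steps 1–5 build the ring A fragment, steps 6–8 build the ring B fragment, and steps 9–10 join them and close ring C.
Longest linear sequence: 7 steps (1, 2, 3, 4, 5, 9, 10).

**Three steps most likely to fail**

Step 9 is the first risk. The di-ortho-substituted acid chloride is hindered, and the phenoxide oxygen may be acylated in place of the enolate carbon. The fallback sets out from 9 (together with 15) and comes back to the route at 18. Compound 9 is deliberately O-acylated with 15 in pyridine with catalytic DMAP at rt to give 2-acetyl-3,4-dimethoxyphenyl 2,3,4,6-tetramethoxybenzoate F1. The aroyl group is then moved from oxygen to carbon intramolecularly by a Baker–Venkataraman rearrangement with LiN(SiMe3)2 (2.2 equiv) in THF, −78 °C → rt. This gives the same diketonate 17, and a dilute HCl quench turns it into 18. Any O-acylated material recovered from step 9 can be fed into this sequence as well.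

Step 10 is the second risk. Hot acid could cleave the peri 5-methoxy group or protodeacylate the very electron-rich aryl ketone. The fallback sets out from 11 (together with 9) and comes back at 20, avoiding both the diketone and strong acid.
- Vilsmeier–Haack formylation of 11 (POCl3, DMF, 0 → 60 °C) gives dimethyl[(2,3,4,6-tetramethoxyphenyl)methylidene]ammonium chloride F2.
- Aqueous NaOAc hydrolyses this salt to 2,3,4,6-tetramethoxybenzaldehyde F3.
- An intermolecular Claisen–Schmidt aldol condensation of F3 with 9 (KOH, EtOH–H2O, rt, 48 h, then acidify) gives (E)-1-(6-hydroxy-2,3-dimethoxyphenyl)-3-(2,3,4,6-tetramethoxyphenyl)prop-2-en-1-one F4.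
- Oxidative cyclisation of the chalcone with I2 (10 mol %) in DMSO at 120 °C closes ring C and dehydrogenates it to 20, with DMSO as the terminal oxidant. Keeping the iodine catalytic limits iodination of ring B.

Step 8 is the third risk. The HCl that is evolved can protodecarboxylate the electron-rich acid, and the chloride cannot be purified before use. The fallback sets out from 14 and comes back at 18. Acid 14 is activated without any HCl by 1,1'-carbonyldiimidazole (1.2 equiv, THF, rt → 40 °C until gas evolution stops). This gives the isolable acyl donor (1H-imidazol-1-yl)(2,3,4,6-tetramethoxyphenyl)methanone F5. F5 is added in place of 15 to dianion 16 under the conditions of step 9 (−78 °C → rt, longer time), giving 17 and, after the acid quench, 18.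

**Further compounds**
F1 | step 9 | 2-acetyl-3,4-dimethoxyphenyl 2,3,4,6-tetramethoxybenzoate | COc1cc(OC)c(C(=O)Oc2ccc(OC)c(OC)c2C(C)=O)c(OC)c1OC
F2 | step 10 | dimethyl[(2,3,4,6-tetramethoxyphenyl)methylidene]ammonium chloride | C[N+](C)=Cc1c(OC)cc(OC)c(OC)c1OC.[Cl-]
F3 | step 10 | 2,3,4,6-tetramethoxybenzaldehyde | COc1cc(OC)c(C=O)c(OC)c1OC
F4 | step 10 | (E)-1-(6-hydroxy-2,3-dimethoxyphenyl)-3-(2,3,4,6-tetramethoxyphenyl)prop-2-en-1-one | COc1cc(OC)c(/C=C/C(=O)c2c(O)ccc(OC)c2OC)c(OC)c1OC
F5 | step 8 | (1H-imidazol-1-yl)(2,3,4,6-tetramethoxyphenyl)methanone | COc1cc(OC)c(C(=O)n2ccnc2)c(OC)c1OC
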